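**Plan**
- Retrosynthesis: the upper flavan is cut at O1–C2, C4–C4a (ring A leaves as a boronic acid), C3–C4 and C4–C6''. The two C–O bonds at C3''/C4'' are then removed to give a flav-3-ene, which is cut at O1''–C2'' and C2''–C3'' to a 2'-hydroxychalcone.
- Forward: ring C'' closes first by reduction–cyclisation of the chalcone, and the diol is then installed on it. The chain grows from C6'' (formyl, then enone), ring A is added by conjugate arylation, and the upper ring C closes last.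
- Enabling feature: in the flav-3-ene, C3''=C4'' of ring C'' is a styrene-type alkene conjugated to ring A'' and flanked by the C2'' aryl stereocentre. Suprafacial addition of O2 across it gives the C3''/C4'' cis-diol on the face that carries the C2'' aryl group.
- Stereochemistry: C2'' comes from chiral chromatography, C3''/C4'' from the dioxygenase, C4 from the (S)-BINAP–rhodium catalyst, and C2 from CBS reduction followed by Mitsunobu inversion.

Key step: step 7

Assumption: a biphenyl dioxygenase variant with the required face selectivity can be found by screening and directed evolution; the ligand antipode in step 17 is assigned from the usual enone-face model for monovalent rhodium–BINAP catalysts.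

Notation: plain locants refer to the upper flavan unit, doubly primed locants to the lower unit. ArL = (3aS,4R,9bR)-6,7-bis(benzyloxy)-4-[4-(benzyloxy)phenyl]-2,2-dimethyl-3a,9b-dihydro-4H-[1,3]dioxolo[4,5-c]chromen-8-yl (protected lower unit, bonded through C6''). ArA = 2,2-diphenyl-4-(prop-2-en-1-yloxy)-1,3-benzodioxol-5-yl (protected ring A).

**Step 1**
Reactants: 1 gallacetophenone (1-(2,3,4-trihydroxyphenyl)ethan-1-one)
Product: 2 1-[2-hydroxy-3,4-bis(methoxymethoxy)phenyl]ethan-1-one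
Conditions: MOMCl (2.2 equiv), K2CO3, acetone, 0 °C → rt
Reagents that add atoms: chloromethyl methyl ether, COCCl
Why: Williamson-type O-alkylation takes the 3- and 4-hydroxyls and spares the 2-hydroxyl, which is hydrogen-bonded to the ketone and later becomes O1''.

**Step 2**
Reactants: 3 4-hydroxybenzaldehyde
Product: 4 4-(methoxymethoxy)benzaldehyde
Conditions: MOMCl, K2CO3, acetone, rt
Reagents that add atoms: chloromethyl methyl ether, COCCl
Why: Williamson-type O-alkylation masks the phenol so that the aldehyde stays electrophilic under the basic aldol conditions.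

**Step 3**
Reactants: 2 1-[2-hydroxy-3,4-bis(methoxymethoxy)phenyl]ethan-1-one; 4 4-(methoxymethoxy)benzaldehyde
Product: 5 (E)-1-[2-hydroxy-3,4-bis(methoxymethoxy)phenyl]-3-[4-(methoxymethoxy)phenyl]prop-2-en-1-one
Conditions: KOH, EtOH, rt
Reagents that add atoms: none
Why: Claisen–Schmidt condensation of a non-enolisable aldehyde with the methyl ketone forms the C2''–C3'' bond as the (E)-enone.

**Step 4**
Reactants: 5 (E)-1-[2-hydroxy-3,4-bis(methoxymethoxy)phenyl]-3-[4-(methoxymethoxy)phenyl]prop-2-en-1-one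
Product: 7 rac-7,8-bis(methoxymethoxy)-2-[4-(methoxymethoxy)phenyl]-2H-chromene, via allylic alcohol 6 (not isolated)
Conditions: NaBH4, i-PrOH/THF, rt → 50 °C; then aq. AcOH, rt
Reagents that add atoms: none
Why: 1,2-reduction of the 2'-hydroxychalcone and cyclodehydration of the resulting allylic alcohol (the classical borohydride route to flav-3-enes) closes ring C'' through the O1''–C2'' bond, giving racemic material.

**Step 5**
Reactants: 7 rac-7,8-bis(methoxymethoxy)-2-[4-(methoxymethoxy)phenyl]-2H-chromene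
Product: 8 rac-2-(4-hydroxyphenyl)-2H-chromene-7,8-diol
Conditions: NaHSO4·SiO2, CH2Cl2, rt, argon
Reagents that add atoms: none
Why: Acetal cleavage of phenolic MOM ethers on silica-supported hydrogen sulfate runs in an aprotic medium at room temperature, which avoids solvent addition to the electron-rich C3''=C4'' bond; any reversible opening at C2'' is harmless while the material is racemic.

**Step 6**
Reactants: 8 rac-2-(4-hydroxyphenyl)-2H-chromene-7,8-diol
Product: 9 (2S)-2-(4-hydroxyphenyl)-2H-chromene-7,8-diol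
Conditions: preparative chiral SFC, amylose tris(3,5-dimethylphenylcarbamate) phase, CO2/MeOH, rt, dark
Reagents that add atoms: none
Why: Enantiomer separation on a polysaccharide carbamate phase under neutral conditions fixes C2'' for the whole lower unit, the (2S) antipode being assigned by electronic circular dichroism.

**Step 7**
Reactants: 9 (2S)-2-(4-hydroxyphenyl)-2H-chromene-7,8-diol
Product: 10 (2R,3R,4R)-2-(4-hydroxyphenyl)-3,4-dihydro-2H-chromene-3,4,7,8-tetrol (2,3-cis-3,4-cis)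
Conditions: resting E. coli cells co-producing an evolved biphenyl dioxygenase (oxygenase, ferredoxin, reductase) and glucose dehydrogenase, D-glucose, air, KH2PO4/K2HPO4 buffer pH 7.0, 5% DMSO, 28 °C, dark
Reagents that add atoms: dioxygen, O=O
Why: Proposed new method: the Rieske [2Fe-2S] cluster passes two electrons from NADH to the mononuclear non-haem iron site, where divalent iron binds O2 and, as a trivalent iron hydroperoxide or the oxo-hydroxo species derived from it, transfers both oxygen atoms suprafacially to C3''=C4'' of 9, so the C3''–O and C4''–O bonds form in one catalytic turnover and the diol is cis by mechanism. The closest known reaction type is the cis-dihydroxylation of 2H-chromenes, indene and 1,2-dihydronaphthalene by toluene and naphthalene dioxygenases, together with the turnover of hydroxylated flavonoid skeletons by biphenyl dioxygenases. No ring is closed in this step. The new stereocentres C3'' (R) and C4'' (R) are fixed by the binding pose in the enzyme pocket, which has to present the 3Re,4Si face (the face carrying the C2'' aryl group, which osmylation would leave untouched) to the iron–oxygen unit. The step needs this face selectivity and alkene-over-arene chemoselectivity; the substrate helps through its electron-rich styrene-type C3''=C4'' bond conjugated to ring A'' and through the para-hydroxyl that disfavours 2',3'-attack on ring B''. The rest must come from the variant selected, which is simpler to find for a single-enantiomer substrate.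

**Step 8**
Reactants: 10 (2R,3R,4R)-2-(4-hydroxyphenyl)-3,4-dihydro-2H-chromene-3,4,7,8-tetrol
Product: 11 (2R,3R,4R)-7,8-bis(benzyloxy)-2-[4-(benzyloxy)phenyl]-3,4-dihydro-2H-chromene-3,4-diol
Conditions: BnBr (3.3 equiv), K2CO3, DMF, rt, argon
Reagents that add atoms: benzyl bromide, BrCc1ccccc1
Why: Williamson etherification under carbonate conditions alkylates only the three phenoxides and leaves the secondary diol free.

**Step 9**
Reactants: 11 (2R,3R,4R)-7,8-bis(benzyloxy)-2-[4-(benzyloxy)phenyl]-3,4-dihydro-2H-chromene-3,4-diol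
Product: 12 (3aS,4R,9bR)-6,7-bis(benzyloxy)-4-[4-(benzyloxy)phenyl]-2,2-dimethyl-3a,9b-dihydro-4H-[1,3]dioxolo[4,5-c]chromene
Conditions: Me2C(OMe)2, PPTS (cat.), acetone, rt
Reagents that add atoms: 2,2-dimethoxypropane, COC(C)(C)OC
Why: Acid-catalysed transketalisation gives the cis-fused isopropylidene acetal that only a 3'',4''-cis diol can form (spatial arrangement unchanged; the C3'' descriptor changes only through priorities).

**Step 10**
Reactants: 12 (3aS,4R,9bR)-6,7-bis(benzyloxy)-4-[4-(benzyloxy)phenyl]-2,2-dimethyl-3a,9b-dihydro-4H-[1,3]dioxolo[4,5-c]chromene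
Product: 13 (3aS,4R,9bR)-6,7-bis(benzyloxy)-4-[4-(benzyloxy)phenyl]-8-bromo-2,2-dimethyl-3a,9b-dihydro-4H-[1,3]dioxolo[4,5-c]chromene
Conditions: NBS (1.05 equiv), MeCN, 0 °C, dark
Reagents that add atoms: N-bromosuccinimide, O=C1CCC(=O)N1Br
Why: Electrophilic aromatic bromination goes to C6'', the position para to the ring oxygen O1'' and ortho to the 7''-benzyloxy group, as in the 4-bromination of 1,2,3-trialkoxybenzenes.

**Step 11**
Reactants: 13 (3aS,4R,9bR)-6,7-bis(benzyloxy)-4-[4-(benzyloxy)phenyl]-8-bromo-2,2-dimethyl-3a,9b-dihydro-4H-[1,3]dioxolo[4,5-c]chromene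
Product: 15 (3aS,4R,9bR)-6,7-bis(benzyloxy)-4-[4-(benzyloxy)phenyl]-2,2-dimethyl-3a,9b-dihydro-4H-[1,3]dioxolo[4,5-c]chromene-8-carbaldehyde, via aryllithium 14 (not isolated)
Conditions: n-BuLi, THF, −78 °C; DMF, −78 → 0 °C; aq. NH4Cl
Reagents that add atoms: N,N-dimethylformamide, CN(C)C=O
Why: Bromine–lithium exchange followed by formylation with DMF forms the C4–C6'' bond under conditions that leave the acetonide and benzyl ethers intact.

**Step 12**
Reactants: 15 ArL–CHO (the 8-carbaldehyde of step 11); 16 1-[4-(benzyloxy)phenyl]ethan-1-one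
Product: 17 (2E)-1-[4-(benzyloxy)phenyl]-3-ArL-prop-2-en-1-one
Conditions: KOH, EtOH/THF, rt → 40 °C
Reagents that add atoms: none
Why: Claisen–Schmidt condensation of the non-enolisable aldehyde with the acetophenone forms the C3–C4 bond as the (E)-chalcone.

**Step 13**
Reactants: 18 pyrogallol (benzene-1,2,3-triol)
Product: 19 2,2-diphenyl-1,3-benzodioxol-4-ol
Conditions: Ph2CCl2, Ph2O, 170 °C
Reagents that add atoms: dichlorodiphenylmethane, ClC(Cl)(c1ccccc1)c1ccccc1
Why: Ketalisation of two adjacent hydroxyls as the hydrogenolysable diphenylmethylene ketal leaves one terminal phenol free, the future O1.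

**Step 14**
Reactants: 19 2,2-diphenyl-1,3-benzodioxol-4-ol
Product: 20 5-bromo-2,2-diphenyl-1,3-benzodioxol-4-ol
Conditions: NBS, i-Pr2NH (10 mol%), CH2Cl2, 0 °C
Reagents that add atoms: N-bromosuccinimide, O=C1CCC(=O)N1Br
Why: Amine-mediated ortho-selective bromination of a phenol puts bromine on the single free ortho position, the carbon that will become C4a.

**Step 15**
Reactants: 20 5-bromo-2,2-diphenyl-1,3-benzodioxol-4-ol
Product: 21 5-bromo-2,2-diphenyl-4-(prop-2-en-1-yloxy)-1,3-benzodioxole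
Conditions: allyl bromide, K2CO3, DMF, rt
Reagents that add atoms: allyl bromide, C=CCBr
Why: Williamson etherification installs an allyl group that zerovalent palladium can later remove without touching benzyl ethers or ketals.

**Step 16**
Reactants: 21 5-bromo-2,2-diphenyl-4-(prop-2-en-1-yloxy)-1,3-benzodioxole
Product: 23 [2,2-diphenyl-4-(prop-2-en-1-yloxy)-1,3-benzodioxol-5-yl]boronic acid, via aryllithium 22 (not isolated)
Conditions: n-BuLi, THF, −78 °C; B(Oi-Pr)3, −78 °C → rt; aq. NH4Cl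
Reagents that add atoms: triisopropyl borate, CC(C)OB(OC(C)C)OC(C)C; water, O
Why: Bromine–lithium exchange at −78 °C outruns any reaction of the allyl ether, and borylation of the aryllithium followed by hydrolysis gives the ArA boronic acid.

**Step 17**
Reactants: 17 (2E)-1-[4-(benzyloxy)phenyl]-3-ArL-prop-2-en-1-one; 23 [2,2-diphenyl-4-(prop-2-en-1-yloxy)-1,3-benzodioxol-5-yl]boronic acid
Product: 24 (3R)-1-[4-(benzyloxy)phenyl]-3-ArL-3-ArA-propan-1-one
Conditions: [Rh(OH)((S)-BINAP)]2 (3 mol%), 23 (2.5 equiv), 1,4-dioxane/H2O (10:1), 40 °C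
Reagents that add atoms: none
Why: In this Hayashi–Miyaura conjugate arylation the aryl–rhodium species inserts the enone from the face that is Si at both C2 and C3, the face selected by the (S)-ligand in the accepted model, which forms the C4–C4a bond and sets the diarylmethine centre under catalyst control (R here by priority; it becomes 4S in the target).

**Step 18**
Reactants: 24 (3R)-1-[4-(benzyloxy)phenyl]-3-ArL-3-ArA-propan-1-one
Product: 25 (1R,3R)-1-[4-(benzyloxy)phenyl]-3-ArL-3-ArA-propan-1-ol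
Conditions: (S)-2-methyl-CBS-oxazaborolidine (20 mol%), catecholborane, toluene, −78 → −40 °C
Reagents that add atoms: none
Why: In this Corey–Bakshi–Shibata reduction the (S)-oxazaborolidine delivers hydride to the Si face of the aryl ketone (aryl as the large group) to give the (1R)-carbinol, with catecholborane as a hydride source that does not hydroborate the allyl ether at low temperature.

**Step 19**
Reactants: 25 (1R,3R)-1-[4-(benzyloxy)phenyl]-3-ArL-3-ArA-propan-1-ol
Product: 26 (1R,3R)-1-[4-(benzyloxy)phenyl]-3-ArL-3-(4-hydroxy-2,2-diphenyl-1,3-benzodioxol-5-yl)propan-1-ol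
Conditions: Pd(PPh3)4 (5 mol%), morpholine, THF, rt
Reagents that add atoms: none
Why: Allyl transfer to morpholine through a zerovalent palladium catalyst (Tsuji–Trost deallylation) frees only the phenol ortho to the diarylmethine carbon.

**Step 20**
Reactants: 26 (1R,3R)-1-[4-(benzyloxy)phenyl]-3-ArL-3-(4-hydroxy-2,2-diphenyl-1,3-benzodioxol-5-yl)propan-1-ol
Product: 27 (6R,8S)-8-[4-(benzyloxy)phenyl]-6-ArL-2,2-diphenyl-7,8-dihydro-6H-[1,3]dioxolo[4,5-h]chromene (upper flavan 2S,4R by priority; 2,4-trans)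
Conditions: PPh3, DIAD, THF (0.01 M), 0 °C → rt
Reagents that add atoms: none
Why: In this intramolecular Mitsunobu etherification the phenol displaces the activated carbinol oxygen in a 6-exo-tet SN2 step with inversion, which closes the upper ring C and turns the (1R)-carbinol into C2 (S), trans to the C4 aryl group.

**Step 21**
Reactants: 27 (6R,8S)-8-[4-(benzyloxy)phenyl]-6-ArL-2,2-diphenyl-7,8-dihydro-6H-[1,3]dioxolo[4,5-h]chromene
Product: 28 (2R,3R,4R)-7,8-bis(benzyloxy)-2-[4-(benzyloxy)phenyl]-6-{(6R,8S)-8-[4-(benzyloxy)phenyl]-2,2-diphenyl-7,8-dihydro-6H-[1,3]dioxolo[4,5-h]chromen-6-yl}-3,4-dihydro-2H-chromene-3,4-diol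
Conditions: AcOH/H2O/THF (3:1:1), 40 °C
Reagents that add atoms: none
Why: Mild aqueous acid hydrolyses the aliphatic isopropylidene acetal through the oxocarbenium ion at the ketal carbon, so the C4''–O bond is not broken and the benzyl ethers and the diaryl ketal stay in place.

**Step 22**
Reactants: 28 (the hexa-protected diol of step 21)
Product: 29 (2R,3R,4R)-6-[(2S,4S)-7,8-dihydroxy-2-(4-hydroxyphenyl)-3,4-dihydro-2H-chromen-4-yl]-2-(4-hydroxyphenyl)-3,4-dihydro-2H-chromene-3,4,7,8-tetrol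
Conditions: H2 (1 atm), Pd(OH)2/C, THF/MeOH, rt
Reagents that add atoms: none
Why: Neutral hydrogenolysis removes the four benzyl ethers and the diphenylmethylene ketal in one operation, as is standard for benzylated flavan-3-ols and proanthocyanidins, so the acid-sensitive target is released from a neutral medium.

**Compound list**
1 | gallacetophenone (1-(2,3,4-trihydroxyphenyl)ethan-1-one) | CC(=O)c1ccc(O)c(O)c1O | starting material
2 | 1-[2-hydroxy-3,4-bis(methoxymethoxy)phenyl]ethan-1-one | CC(=O)c1ccc(OCOC)c(OCOC)c1O | intermediate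
3 | 4-hydroxybenzaldehyde | O=Cc1ccc(O)cc1 | starting material
4 | 4-(methoxymethoxy)benzaldehyde | COCOc1ccc(C=O)cc1 | intermediate
5 | (E)-1-[2-hydroxy-3,4-bis(methoxymethoxy)phenyl]-3-[4-(methoxymethoxy)phenyl]prop-2-en-1-one | COCOc1ccc(/C=C/C(=O)c2ccc(OCOC)c(OCOC)c2O)cc1 | intermediate
6 | rac-(E)-1-[2-hydroxy-3,4-bis(methoxymethoxy)phenyl]-3-[4-(methoxymethoxy)phenyl]prop-2-en-1-ol | COCOc1ccc(/C=C/C(O)c2ccc(OCOC)c(OCOC)c2O)cc1 | intermediate
7 | rac-7,8-bis(methoxymethoxy)-2-[4-(methoxymethoxy)phenyl]-2H-chromene | COCOc1ccc(C2C=Cc3ccc(OCOC)c(OCOC)c3O2)cc1 | intermediate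
8 | rac-2-(4-hydroxyphenyl)-2H-chromene-7,8-diol | Oc1ccc(C2C=Cc3ccc(O)c(O)c3O2)cc1 | intermediate
9 | (2S)-2-(4-hydroxyphenyl)-2H-chromene-7,8-diol | c1cc2c(c(O)c1O)O[C@H](c1ccc(O)cc1)C=C2 | intermediate
10 | (2R,3R,4R)-2-(4-hydroxyphenyl)-3,4-dihydro-2H-chromene-3,4,7,8-tetrol | c1cc2c(c(O)c1O)O[C@H](c1ccc(O)cc1)[C@H](O)[C@@H]2O | intermediate
11 | (2R,3R,4R)-7,8-bis(benzyloxy)-2-[4-(benzyloxy)phenyl]-3,4-dihydro-2H-chromene-3,4-diol | c1cc2c(c(OCc3ccccc3)c1OCc1ccccc1)O[C@H](c1ccc(OCc3ccccc3)cc1)[C@H](O)[C@@H]2O | intermediate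
12 | (3aS,4R,9bR)-6,7-bis(benzyloxy)-4-[4-(benzyloxy)phenyl]-2,2-dimethyl-3a,9b-dihydro-4H-[1,3]dioxolo[4,5-c]chromene | c1cc2c(c(OCc3ccccc3)c1OCc1ccccc1)O[C@H](c1ccc(OCc3ccccc3)cc1)[C@@H]1OC(C)(C)O[C@H]21 | intermediate
13 | (3aS,4R,9bR)-6,7-bis(benzyloxy)-4-[4-(benzyloxy)phenyl]-8-bromo-2,2-dimethyl-3a,9b-dihydro-4H-[1,3]dioxolo[4,5-c]chromene | Brc1cc2c(c(OCc3ccccc3)c1OCc1ccccc1)O[C@H](c1ccc(OCc3ccccc3)cc1)[C@@H]1OC(C)(C)O[C@H]21 | intermediate
14 | [(3aS,4R,9bR)-6,7-bis(benzyloxy)-4-[4-(benzyloxy)phenyl]-2,2-dimethyl-3a,9b-dihydro-4H-[1,3]dioxolo[4,5-c]chromen-8-yl]lithium | [Li]c1cc2c(c(OCc3ccccc3)c1OCc1ccccc1)O[C@H](c1ccc(OCc3ccccc3)cc1)[C@@H]1OC(C)(C)O[C@H]21 | intermediate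
15 | (3aS,4R,9bR)-6,7-bis(benzyloxy)-4-[4-(benzyloxy)phenyl]-2,2-dimethyl-3a,9b-dihydro-4H-[1,3]dioxolo[4,5-c]chromene-8-carbaldehyde | O=Cc1cc2c(c(OCc3ccccc3)c1OCc1ccccc1)O[C@H](c1ccc(OCc3ccccc3)cc1)[C@@H]1OC(C)(C)O[C@H]21 | intermediate
16 | 1-[4-(benzyloxy)phenyl]ethan-1-one | CC(=O)c1ccc(OCc2ccccc2)cc1 | starting material
17 | (2E)-1-[4-(benzyloxy)phenyl]-3-ArL-prop-2-en-1-one | O=C(/C=C/c1cc2c(c(OCc3ccccc3)c1OCc1ccccc1)O[C@H](c1ccc(OCc3ccccc3)cc1)[C@@H]1OC(C)(C)O[C@H]21)c1ccc(OCc2ccccc2)cc1 | intermediate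
18 | pyrogallol (benzene-1,2,3-triol) | Oc1cccc(O)c1O | starting material
19 | 2,2-diphenyl-1,3-benzodioxol-4-ol | Oc1cccc2OC(c3ccccc3)(c3ccccc3)Oc12 | intermediate
20 | 5-bromo-2,2-diphenyl-1,3-benzodioxol-4-ol | Oc1c(Br)ccc2OC(c3ccccc3)(c3ccccc3)Oc12 | intermediate
21 | 5-bromo-2,2-diphenyl-4-(prop-2-en-1-yloxy)-1,3-benzodioxole | C=CCOc1c(Br)ccc2OC(c3ccccc3)(c3ccccc3)Oc12 | intermediate
22 | [2,2-diphenyl-4-(prop-2-en-1-yloxy)-1,3-benzodioxol-5-yl]lithium | [Li]c1ccc2OC(c3ccccc3)(c3ccccc3)Oc2c1OCC=C | intermediate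
23 | [2,2-diphenyl-4-(prop-2-en-1-yloxy)-1,3-benzodioxol-5-yl]boronic acid | OB(O)c1ccc2OC(c3ccccc3)(c3ccccc3)Oc2c1OCC=C | intermediate
24 | (3R)-1-[4-(benzyloxy)phenyl]-3-ArL-3-ArA-propan-1-one | O=C(C[C@@H](c1cc2c(c(OCc3ccccc3)c1OCc1ccccc1)O[C@H](c1ccc(OCc3ccccc3)cc1)[C@@H]1OC(C)(C)O[C@H]21)c1ccc2OC(c3ccccc3)(c3ccccc3)Oc2c1OCC=C)c1ccc(OCc2ccccc2)cc1 | intermediate
25 | (1R,3R)-1-[4-(benzyloxy)phenyl]-3-ArL-3-ArA-propan-1-ol | O[C@H](C[C@@H](c1cc2c(c(OCc3ccccc3)c1OCc1ccccc1)O[C@H](c1ccc(OCc3ccccc3)cc1)[C@@H]1OC(C)(C)O[C@H]21)c1ccc2OC(c3ccccc3)(c3ccccc3)Oc2c1OCC=C)c1ccc(OCc2ccccc2)cc1 | intermediate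
26 | (1R,3R)-1-[4-(benzyloxy)phenyl]-3-ArL-3-(4-hydroxy-2,2-diphenyl-1,3-benzodioxol-5-yl)propan-1-ol | O[C@H](C[C@@H](c1cc2c(c(OCc3ccccc3)c1OCc1ccccc1)O[C@H](c1ccc(OCc3ccccc3)cc1)[C@@H]1OC(C)(C)O[C@H]21)c1ccc2OC(c3ccccc3)(c3ccccc3)Oc2c1O)c1ccc(OCc2ccccc2)cc1 | intermediate
27 | (6R,8S)-8-[4-(benzyloxy)phenyl]-6-ArL-2,2-diphenyl-7,8-dihydro-6H-[1,3]dioxolo[4,5-h]chromene | c1ccccc1COc1ccc([C@@H]2C[C@@H](c3cc4c(c(OCc5ccccc5)c3OCc3ccccc3)O[C@H](c3ccc(OCc5ccccc5)cc3)[C@@H]3OC(C)(C)O[C@H]43)c3ccc4OC(c5ccccc5)(c5ccccc5)Oc4c3O2)cc1 | intermediate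
28 | (2R,3R,4R)-7,8-bis(benzyloxy)-2-[4-(benzyloxy)phenyl]-6-{(6R,8S)-8-[4-(benzyloxy)phenyl]-2,2-diphenyl-7,8-dihydro-6H-[1,3]dioxolo[4,5-h]chromen-6-yl}-3,4-dihydro-2H-chromene-3,4-diol | c1ccccc1COc1ccc([C@@H]2C[C@@H](c3cc4c(c(OCc5ccccc5)c3OCc3ccccc3)O[C@H](c3ccc(OCc5ccccc5)cc3)[C@H](O)[C@@H]4O)c3ccc4OC(c5ccccc5)(c5ccccc5)Oc4c3O2)cc1 | intermediate
29 | (2R,3R,4R)-6-[(2S,4S)-7,8-dihydroxy-2-(4-hydroxyphenyl)-3,4-dihydro-2H-chromen-4-yl]-2-(4-hydroxyphenyl)-3,4-dihydro-2H-chromene-3,4,7,8-tetrol | Oc1ccc([C@@H]2C[C@@H](c3cc4c(c(O)c3O)O[C@H](c3ccc(O)cc3)[C@H](O)[C@@H]4O)c3ccc(O)c(O)c3O2)cc1 | target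

**Step count and risks**
Total: 22 steps. Longest linear sequence: 17 steps (steps 1, 3–12 and 17–22).

Steps most likely to fail:

1. Step 7. Oxygen may be delivered to the face away from the C2'' aryl group, the enzyme may instead dioxygenate an arene ring or hydroxylate a benzylic position, or turnover may be too slow to outrun autoxidation of the catechol substrate. The fallback sets out from 9 and returns at 11. Benzylation of 9 (BnBr, K2CO3, DMF) gives (2S)-7,8-bis(benzyloxy)-2-[4-(benzyloxy)phenyl]-2H-chromene F1. Woodward cis-hydroxylation (I2, AgOAc, AcOH, rt; then wet AcOH, 80 °C) starts with iodonium formation on the face away from the C2'' aryl group and anti opening at benzylic C4'' to the trans-iodoacetate (2R,3R,4R)-7,8-bis(benzyloxy)-2-[4-(benzyloxy)phenyl]-3-iodo-3,4-dihydro-2H-chromen-4-yl acetate F2. Silver-assisted displacement of iodide by the neighbouring acetate with inversion at C3'' and hydrolysis of the bridged acetoxonium ion then place both oxygens on the aryl face. The product is the monoacetate (2R,3R,4R)-7,8-bis(benzyloxy)-2-[4-(benzyloxy)phenyl]-4-hydroxy-3,4-dihydro-2H-chromen-3-yl acetate F3 (its 4-acetate regioisomer converges). K2CO3/MeOH then gives 11.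

2. Step 17. The two ortho-alkoxy aryl groups may slow insertion so that protodeboronation takes over, and catalyst control of the enone face may be incomplete. The fallback sets out from 15 and 21 and returns at 24. Wittig olefination of 15 with (4S)-4-phenyl-3-[(triphenyl-λ5-phosphanylidene)acetyl]-1,3-oxazolidin-2-one (toluene, 80 °C) gives (4S)-3-[(2E)-3-ArL-prop-2-enoyl]-4-phenyl-1,3-oxazolidin-2-one F4. Bromide 21 and Mg (THF) give bromo[2,2-diphenyl-4-(prop-2-en-1-yloxy)-1,3-benzodioxol-5-yl]magnesium F5. With CuBr·SMe2 (THF, −40 °C) F5 adds to the magnesium-chelated imide anti to the 4-phenyl group, the same Si face of C3, to give (4S)-3-[(3R)-3-ArL-3-ArA-propanoyl]-4-phenyl-1,3-oxazolidin-2-one F6. Transamidation (MeNHOMe·HCl, AlMe3, CH2Cl2, 0 °C) gives the Weinreb amide (3R)-N-methoxy-N-methyl-3-ArL-3-ArA-propanamide F7, and 4-BnOC6H4MgBr (THF, 0 °C) converts it into 24.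

3. Step 20. The activated para-alkoxybenzylic carbinol may ionise before the phenol attacks, which would erode the configuration at C2 or lead to elimination. The fallback sets out from 24 and returns at 27, and it never breaks the carbinol C–O bond. Reduction of 24 with the antipodal (R)-2-methyl-CBS-oxazaborolidine and catecholborane gives (1S,3R)-1-[4-(benzyloxy)phenyl]-3-ArL-3-ArA-propan-1-ol F8. Deallylation as in step 19 gives (1S,3R)-1-[4-(benzyloxy)phenyl]-3-ArL-3-(4-hydroxy-2,2-diphenyl-1,3-benzodioxol-5-yl)propan-1-ol F9. Phenol-selective triflation (PhNTf2, K2CO3, MeCN, rt) gives (1S,3S)-1-[4-(benzyloxy)phenyl]-3-ArL-3-[2,2-diphenyl-4-(trifluoromethanesulfonyloxy)-1,3-benzodioxol-5-yl]propan-1-ol F10. Palladium-catalysed intramolecular aryl etherification (Pd2(dba)3, 2-(di-tert-butylphosphino)-2',4',6'-triisopropylbiphenyl, K3PO4, toluene, 80 °C) joins the carbinol oxygen to C8a with retention at the carbinol carbon and gives 27.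

**Further compounds**
F1 | step 7 | (2S)-7,8-bis(benzyloxy)-2-[4-(benzyloxy)phenyl]-2H-chromene | c1cc2c(c(OCc3ccccc3)c1OCc1ccccc1)O[C@H](c1ccc(OCc3ccccc3)cc1)C=C2
F2 | step 7 | (2R,3R,4R)-7,8-bis(benzyloxy)-2-[4-(benzyloxy)phenyl]-3-iodo-3,4-dihydro-2H-chromen-4-yl acetate | c1cc2c(c(OCc3ccccc3)c1OCc1ccccc1)O[C@H](c1ccc(OCc3ccccc3)cc1)[C@@H](I)[C@@H]2OC(C)=O
F3 | step 7 | (2R,3R,4R)-7,8-bis(benzyloxy)-2-[4-(benzyloxy)phenyl]-4-hydroxy-3,4-dihydro-2H-chromen-3-yl acetate | c1cc2c(c(OCc3ccccc3)c1OCc1ccccc1)O[C@H](c1ccc(OCc3ccccc3)cc1)[C@H](OC(C)=O)[C@@H]2O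
F4 | step 17 | (4S)-3-[(2E)-3-ArL-prop-2-enoyl]-4-phenyl-1,3-oxazolidin-2-one | O=C1OC[C@H](c2ccccc2)N1C(=O)/C=C/c1cc2c(c(OCc3ccccc3)c1OCc1ccccc1)O[C@H](c1ccc(OCc3ccccc3)cc1)[C@@H]1OC(C)(C)O[C@H]21
F5 | step 17 | bromo[2,2-diphenyl-4-(prop-2-en-1-yloxy)-1,3-benzodioxol-5-yl]magnesium | Br[Mg]c1ccc2OC(c3ccccc3)(c3ccccc3)Oc2c1OCC=C
F6 | step 17 | (4S)-3-[(3R)-3-ArL-3-ArA-propanoyl]-4-phenyl-1,3-oxazolidin-2-one | O=C1OC[C@H](c2ccccc2)N1C(=O)C[C@@H](c1cc2c(c(OCc3ccccc3)c1OCc1ccccc1)O[C@H](c1ccc(OCc3ccccc3)cc1)[C@@H]1OC(C)(C)O[C@H]21)c1ccc2OC(c3ccccc3)(c3ccccc3)Oc2c1OCC=C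
F7 | step 17 | (3R)-N-methoxy-N-methyl-3-ArL-3-ArA-propanamide | CON(C)C(=O)C[C@@H](c1cc2c(c(OCc3ccccc3)c1OCc1ccccc1)O[C@H](c1ccc(OCc3ccccc3)cc1)[C@@H]1OC(C)(C)O[C@H]21)c1ccc2OC(c3ccccc3)(c3ccccc3)Oc2c1OCC=C
F8 | step 20 | (1S,3R)-1-[4-(benzyloxy)phenyl]-3-ArL-3-ArA-propan-1-ol | O[C@@H](C[C@@H](c1cc2c(c(OCc3ccccc3)c1OCc1ccccc1)O[C@H](c1ccc(OCc3ccccc3)cc1)[C@@H]1OC(C)(C)O[C@H]21)c1ccc2OC(c3ccccc3)(c3ccccc3)Oc2c1OCC=C)c1ccc(OCc2ccccc2)cc1
F9 | step 20 | (1S,3R)-1-[4-(benzyloxy)phenyl]-3-ArL-3-(4-hydroxy-2,2-diphenyl-1,3-benzodioxol-5-yl)propan-1-ol | O[C@@H](C[C@@H](c1cc2c(c(OCc3ccccc3)c1OCc1ccccc1)O[C@H](c1ccc(OCc3ccccc3)cc1)[C@@H]1OC(C)(C)O[C@H]21)c1ccc2OC(c3ccccc3)(c3ccccc3)Oc2c1O)c1ccc(OCc2ccccc2)cc1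
F10 | step 20 | (1S,3S)-1-[4-(benzyloxy)phenyl]-3-ArL-3-[2,2-diphenyl-4-(trifluoromethanesulfonyloxy)-1,3-benzodioxol-5-yl]propan-1-ol | O[C@@H](C[C@@H](c1cc2c(c(OCc3ccccc3)c1OCc1ccccc1)O[C@H](c1ccc(OCc3ccccc3)cc1)[C@@H]1OC(C)(C)O[C@H]21)c1ccc2OC(c3ccccc3)(c3ccccc3)Oc2c1OS(=O)(=O)C(F)(F)F)c1ccc(OCc2ccccc2)cc1
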